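A slow loss hides easily in a short row of readings. Spring is the close neighbour of epsilon: the same [starting material] but less coupling partner. In both flasks the partner is the limiting reagent, so single product has a ceiling at partner charge over starting charge, 32.4% in spring and 50.0% in epsilon. Spring's readings average 28.8% and show no trend, so a slow decay does not stand out in them.

| setting | spring | autumn | epsilon | gamma | alpha |
|---|---|---|---|---|---|
| starting material | 0.17 M | 0.17 M | 0.17 M | 0.17 M | 0.17 M |
| coupling partner | 0.055 M | 0.27 M | 0.0850 M | 0.136 M | 0.425 M |
| remark | run made earlier | run made earlier |  |  |  |
| time |  |  | 20 h | 20 h | 20 h |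

- spring (time / h: single product / %, bis adduct / %): 4.00: 28, 0; 8.00: 27, 0; 10.0: 33, 4; 15.0: 27, 1
- autumn (time / h: single product / %, bis adduct / %): 4.00: 82, 9; 8.00: 77, 18; 10.0: 70, 21; 15.0: 63, 25

(readings scatter by 2 percentage points)

* final single product, as a percentage of the starting material charged, for each flask in turn (epsilon, gamma, alpha)

- reactions considered so far: starting material + coupling partner -> single product; coupling partner + single product <-> bis adduct; single product -> decomposed reagent

Autumn offers a better measure: decomposition lowers the sum of single product and bis adduct, while the second coupling leaves that sum unchanged. Between its first and last pairs of readings, 6.50 h apart, that sum falls by 3.5 percentage points. Against a mean single product of 73.0%, I take this as a rough reading of the decay, 0.00738 h⁻¹. Over spring's readings that costs 2.3 points, beside a scatter of 2 points per reading.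

Early in autumn, the readings show bis adduct forming, net of any return, at 0.0283 h⁻¹ per unit of single product, a pseudo-first-order rate, at a [coupling partner] near 0.0771 M. Dividing one drain by the other removes time and [single product]. The result, 0.0201 M, is the crossover concentration: the [coupling partner] at which single product is lost equally to decomposition and to the second coupling.

Epsilon starts above it, but I expect the first coupling to carry [coupling partner] below it; my own estimate then applies the decay to the ceiling, which gives 43.1% at 20 h. Alpha's excess of 0.255 M stands above crossover, so there I expect the second coupling to lead. The forecast gives 44%, 69% and 40%, reading spring as “its own decomposition is slow”.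

The flasks give 40.2%, 61.4% and 38.0%.

    starting material + coupling partner → single product (k = 0.00130 M⁻¹ s⁻¹)
    coupling partner + single product ⇌ bis adduct (K = 8.50 M⁻¹, k = 1.20 × 10⁻⁴ M⁻¹ s⁻¹)
    single product → decomposed reagent (k = 2.90 × 10⁻⁶ s⁻¹)

In epsilon, decomposition has a half-life of 66 h, long against the 20 h run, yet [coupling partner] at 10.0 h is 7.91 × 10⁻⁴ M, far below crossover, and the end holds 8.34% decomposed reagent against 0.702% bis adduct. Alpha at 20.0 h holds 0.168 M of coupling partner, far above crossover, with 10.9% decomposed reagent against 51.1% bis adduct.

All runs are calculated with made-up constants.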